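**Retrosynthetic overview**

1. Target ⇐ oxidative γ-lactonisation (C6–O to C12), hydroxyl-directed C1=C2 epoxidation, reduction of the C3 and C8 carbonyls and C8 angeloylation ⇐ a (Z,Z)-cyclodecadiene-1,6-dione.
2. Feature used: C3 and C8 both carry oxygen and face each other 1,6 across the ten-membered ring. The arc C3–C4(CH3)=C5–C6–C7–C8 is a carvone-type cyclohexene and the arc C8–C9–C10–C1(CH3)=C2–C3 a second cyclohexene, so a C3–C8 bond turns the macrocycle into a cis-fused hexahydronaphthalene-4a,8a-diol. Glycol cleavage of that bond is the key disconnection.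
3. Bicyclic diol ⇐ ring-closing metathesis (C1=C2, ring B) ⇐ vinyl addition at C3 and 3-methylbut-3-enyl addition at C8 of a ring A ketol, with carbon as the nucleophile at both carbinols.
4. Ring A ⇐ (R)-carvone: C12 oxygen by allylic chlorination; C6 oxygen by α'-hydroxylation and Mitsunobu inversion; Wharton 1,3-transposition moves the carbonyl from C5 to C3, so the C6 oxygen becomes γ and C8 the new α' position.
5. Ring order: ring A (chiral pool) → ring B (metathesis) → ten-membered ring (C3–C8 scission) → epoxide → lactone.

Key step: step 17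

Remark on numbering: C1–C13 are the carbons of the target (C1 methyl-bearing epoxide carbon, C2 epoxide CH, C3 carbinol, C4=C5 alkene, C6 lactone O–CH, C7 ring-fusion CH, C8 angelate carbinol, C9/C10 CH2, C11 lactone α-carbon, C12 carbonyl, C13 exocyclic CH2). The same labels are used for every intermediate. In (R)-carvone the carbonyl carbon is C5, the methyl-bearing carbon C4, the alkene CH C3, the CH2 next to it C8, the stereocentre C7 and the CH2 next to the carbonyl C6.

Remark on one assumption: 4-bromo-2-methylbut-1-ene (17) is taken as a purchased reagent; it is the Appel bromide of 3-methylbut-3-en-1-ol.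

**Step 1**
Reactants: 1 (R)-(−)-carvone
Product: 2 (5R)-5-(3-chloroprop-1-en-2-yl)-2-methylcyclohex-2-en-1-one
Conditions: Ca(OCl)2, CO2 (dry ice), CH2Cl2/H2O, 0 °C
Reagents that add atoms: calcium hypochlorite, [Ca+2].[O-]Cl.[O-]Cl
Why: Ene-type allylic chlorination by HOCl attacks only the electron-rich 1,1-disubstituted alkene and not the enone; chlorine ends on the terminal carbon with a shift of the double bond, so the side chain stays a 2-substituted allyl unit and C7 is untouched.

**Step 2**
Reactants: 2 (5R)-5-(3-chloroprop-1-en-2-yl)-2-methylcyclohex-2-en-1-one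
Product: 4 (5R)-5-(3-hydroxyprop-1-en-2-yl)-2-methylcyclohex-2-en-1-one, via allylic acetate 3 (not isolated)
Conditions: KOAc, NaI (cat.), DMF, 60 °C; then K2CO3 (cat.), MeOH, rt
Reagents that add atoms: potassium acetate, CC(=O)[O-].[K+]
Why: SN2 displacement of the primary allylic chloride by acetate (iodide catalysis) followed by carbonate-catalysed transesterification with methanol; no stereocentre is involved.

**Step 3**
Reactants: 4 (5R)-5-(3-hydroxyprop-1-en-2-yl)-2-methylcyclohex-2-en-1-one
Product: 5 (5R)-5-[3-(tert-butyldimethylsilyloxy)prop-1-en-2-yl]-2-methylcyclohex-2-en-1-one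
Conditions: TBSCl, imidazole, DMF, rt
Reagents that add atoms: tert-butyldimethylsilyl chloride, CC(C)(C)[Si](C)(C)Cl
Why: Standard silylation of a primary alcohol gives an ether that withstands the peroxide, amide base, hydrazine and organometallic steps that follow.

**Step 4**
Reactants: 5 (5R)-5-[3-(tert-butyldimethylsilyloxy)prop-1-en-2-yl]-2-methylcyclohex-2-en-1-one
Product: 6 (1R,4R,6R)-4-[3-(tert-butyldimethylsilyloxy)prop-1-en-2-yl]-1-methyl-7-oxabicyclo[4.1.0]heptan-2-one (epoxide oxygen trans to the C7 side chain)
Conditions: 30% H2O2, NaOH (cat.), MeOH, 0 °C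
Reagents that add atoms: hydrogen peroxide, OO
Why: Weitz–Scheffer nucleophilic epoxidation: hydroperoxide adds to the enone β-carbon C3 on the face opposite the C7 side chain and the enolate closes the oxirane, as for carvone itself, while the isolated alkene does not react; the two new centres are erased again in steps 9 and 10.

**Step 5**
Reactants: 6 trans-epoxy ketone
Product: 7 C6-hydroxy epoxy ketone with the C6 hydroxyl trans to the C7 side chain
Conditions: NaN(SiMe3)2, THF, −78 °C; then 2-(benzenesulfonyl)-3-phenyloxaziridine, −78 °C; aq. NH4Cl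
Reagents that add atoms: 2-(benzenesulfonyl)-3-phenyloxaziridine, O=S(=O)(N1OC1c1ccccc1)c1ccccc1
Why: Davis enolate hydroxylation: C6 carries the only enolisable hydrogens, and the oxaziridine should transfer oxygen to the enolate face opposite the adjacent C7 side chain, giving the C6 hydroxyl trans to it.

**Step 6**
Reactants: 7 trans C6-hydroxy epoxy ketone
Product: 8 C6 4-nitrobenzoate with the ester oxygen cis to the C7 side chain
Conditions: 4-O2NC6H4CO2H, PPh3, DIAD, THF, 0 °C → rt
Reagents that add atoms: 4-nitrobenzoic acid, O=C(O)c1ccc(cc1)[N+](=O)[O-]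
Why: Mitsunobu esterification: SN2 displacement of the carbonyl-activated C6 oxyphosphonium ion by 4-nitrobenzoate (the acid used for hindered secondary alcohols) inverts C6, which places the C6 oxygen cis to the C7 side chain as the lactone requires.

**Step 7**
Reactants: 8 C6 4-nitrobenzoate
Product: 9 C6-hydroxy epoxy ketone with the hydroxyl cis to the C7 side chain
Conditions: K2CO3 (0.2 equiv), MeOH, 0 °C
Reagents that add atoms: none
Why: Carbonate-catalysed transesterification removes the activated aryl ester at 0 °C, mild enough that the α-ketol should not epimerise at C6 and the primary silyl ether and the epoxide survive.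

**Step 8**
Reactants: 9 cis C6-hydroxy epoxy ketone
Product: 10 C6 tert-butyldimethylsilyl ether of 9
Conditions: TBSOTf, 2,6-lutidine, CH2Cl2, −78 °C
Reagents that add atoms: tert-butyldimethylsilyl trifluoromethanesulfonate, CC(C)(C)[Si](C)(C)OS(=O)(=O)C(F)(F)F
Why: Silylation with the triflate and 2,6-lutidine is the standard method for a hindered secondary alcohol and fixes C6 as an ether stable to hydrazine, amide bases and organometallics.

**Step 9**
Reactants: 10 bis-silylated epoxy ketone
Product: 11 4-(tert-butyldimethylsilyloxy)-5-[3-(tert-butyldimethylsilyloxy)prop-1-en-2-yl]-2-methylcyclohex-2-en-1-ol (C6 silyloxy cis to the C7 side chain; C3 hydroxyl trans to both)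
Conditions: N2H4·H2O, AcOH (cat.), MeOH, 0 °C → rt
Reagents that add atoms: none
Why: Wharton transposition: the epoxy hydrazone opens to a vinyl diazene that loses N2, which moves the alkene to C4=C5 and leaves the former epoxide oxygen as the C3 hydroxyl with its C–O bond untouched, while C6 and C7 are not involved.

**Step 10**
Reactants: 11 allylic alcohol
Product: 12 4-(tert-butyldimethylsilyloxy)-5-[3-(tert-butyldimethylsilyloxy)prop-1-en-2-yl]-2-methylcyclohex-2-en-1-one (4,5-cis)
Conditions: MnO2, CH2Cl2, rt
Reagents that add atoms: none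
Why: Oxidation of the allylic alcohol on MnO2 completes the 1,3-transposition of the enone: the carbonyl now sits on C3, the C6 silyloxy group is γ to it and the C8 methylene has become the α' position; no stereocentre changes.

**Step 11**
Reactants: 12 transposed enone
Product: 13 C8-hydroxy enone with the C8 hydroxyl trans to the C7 side chain
Conditions: KN(SiMe3)2, THF, −78 °C; then 2-(benzenesulfonyl)-3-phenyloxaziridine, −78 °C; aq. NH4Cl
Reagents that add atoms: 2-(benzenesulfonyl)-3-phenyloxaziridine, O=S(=O)(N1OC1c1ccccc1)c1ccccc1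
Why: Kinetic deprotonation of the enone at the α' methylene C8 and Davis hydroxylation of the cross-conjugated enolate anti to the C7 side chain give the C8 alcohol; its configuration is of no consequence because C8 is oxidised in step 13.

**Step 12**
Reactants: 13 C8-hydroxy enone; 14 vinylmagnesium bromide
Product: 15 1-vinylcyclohex-2-ene-1,6-diol with the C3 hydroxyl cis to the C6 silyloxy group and the C7 side chain and the C8 hydroxyl trans to them
Conditions: CH2=CHMgBr (3 equiv), THF, −78 → −20 °C; aq. NH4Cl
Reagents that add atoms: vinylmagnesium bromide (14), C=C[Mg]Br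
Why: Grignard 1,2-addition: the first equivalent forms the C8 magnesium alkoxide, the next adds to the C3 carbonyl by axial attack on the chelated half-chair from the face opposite the C7 side chain, as in additions to carvone, so the C3 hydroxyl comes out cis to the C6 and C7 substituents with the vinyl group on the other face.

**Step 13**
Reactants: 15 vinyl diol
Product: 16 6-hydroxy-6-vinylcyclohex-4-en-1-one (C8 ketone, tertiary C3 hydroxyl, C6 silyloxy cis to the C7 side chain)
Conditions: IBX, DMSO, rt
Reagents that add atoms: none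
Why: IBX oxidises the secondary C8 alcohol and leaves the tertiary C3 alcohol alone, without glycol cleavage, and its neutral medium should keep the new α centre C7 from epimerising and the β-silyloxy group from eliminating.

**Step 14**
Reactants: 17 4-bromo-2-methylbut-1-ene
Product: 18 (3-methylbut-3-en-1-yl)magnesium bromide
Conditions: Mg, I2 (cat.), THF, rt → 40 °C
Reagents that add atoms: magnesium, [Mg]
Why: Insertion of magnesium into the primary C–Br bond (Grignard formation); the cyclopropylcarbinyl equilibrium of this homoallyl reagent is degenerate, so its constitution is secure.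

**Step 15**
Reactants: 16 hydroxy ketone; 18 (3-methylbut-3-en-1-yl)magnesium bromide
Product: 20 1-vinyl-6-(3-methylbut-3-en-1-yl)cyclohex-2-ene-1,6-diol with both hydroxyls, the C6 silyloxy group and the C7 side chain on one face and the two alkenyl groups on the other, via (3-methylbut-3-en-1-yl)cerium dichloride 19 (not isolated)
Conditions: CeCl3 (anhydrous), 18 (3 equiv), THF, −78 °C, then 16; aq. NH4Cl
Reagents that add atoms: (3-methylbut-3-en-1-yl)magnesium bromide (18), C=C(C)CC[Mg]Br
Why: Organocerium (Imamoto) 1,2-addition, chosen for its low basicity toward the enolisable β-silyloxy ketone: one equivalent deprotonates the C3 hydroxyl and the C8 carbonyl is then attacked from the β face, because the α face is screened by the pseudoaxial C6 silyloxy group and the C7 side chain, so the new C8 hydroxyl is cis to the C3 hydroxyl and the butenyl chain is cis to the vinyl group.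

**Step 16**
Reactants: 20 triene diol
Product: 21 3-(tert-butyldimethylsilyloxy)-4-[3-(tert-butyldimethylsilyloxy)prop-1-en-2-yl]-1,7-dimethyl-3,4,5,6-tetrahydronaphthalene-4a,8a-diol (cis ring fusion; both hydroxyls on the face of the C6 silyloxy group and the C7 side chain)
Conditions: second-generation Grubbs catalyst [RuCl2(=CHPh)(PCy3)(H2IMes)] (5 mol %), CH2Cl2, 40 °C
Reagents that add atoms: none
Why: Ring-closing metathesis: the ruthenium carbene forms at the vinyl group and closes on the cis-disposed 1,1-disubstituted alkene to a trisubstituted cyclohexene (ring B, cis fused, alkene necessarily cis in the ring), while the ring A alkene and the hindered C11=C13 alkene on the opposite face stay out.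

**Step 17**
Reactants: 21 cis-fused hexahydronaphthalene-4a,8a-diol
Product: 22 (2Z,9Z)-4-(tert-butyldimethylsilyloxy)-5-[3-(tert-butyldimethylsilyloxy)prop-1-en-2-yl]-2,9-dimethylcyclodeca-2,9-diene-1,6-dione
Conditions: Pb(OAc)4 (1.1 equiv), K2CO3, CH2Cl2, −20 → 0 °C; filtered through Celite and used at once
Reagents that add atoms: none
Why: Pb(OAc)4 exchanges two acetates for the cis-disposed C3 and C8 hydroxyls to give a five-membered cyclic lead diester, which collapses in a concerted two-electron fragmentation that breaks the C3–C8 bond and releases Pb(OAc)2 and both carbonyl groups. This is the Criegee glycol cleavage, known to turn decalin-4a,8a-diols into cyclodecane-1,6-diones. No ring is closed by bond formation: the ten-membered ring is the perimeter of the fused bicycle and appears by scission of the shared bond (ring expansion by fragmentation), so no cyclisation mode or entropy is at stake. No stereocentre is created: C3 and C8 become trigonal, C6 and C7 are untouched, and the C1=C2 and C4=C5 alkenes keep the cis geometry imposed by the six-membered rings, hence Z,Z. The step needs only chemoselectivity, which is secured because the substrate holds a single 1,2-diol whose cis ring fusion allows the cyclic ester, while the silyl ethers and the three alkenes are inert to Pb(OAc)4 at 0 °C. Solid K2CO3 takes up the acetic acid so that neither the bis-allylic carbinol nor the enolisable β-silyloxy dione meets acid, and the dione is reduced directly in step 18 to forestall transannular aldol, Nazarov and elimination pathways.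

**Step 18**
Reactants: 22 (Z,Z)-cyclodecadiene-1,6-dione
Product: 23 C8 alcohol of 22 (C8 hydroxyl cis, in the ring sense, to the C7 side chain; C3 dienone intact)
Conditions: NaBH4, MeOH/CH2Cl2, −78 °C
Reagents that add atoms: none
Why: Borohydride reduction: at −78 °C the isolated C8 ketone should react well before the cross-conjugated dienone (the selectivity used for 17-keto steroidal 1,4-dien-3-ones), and hydride is expected to come in past the C7 hydrogen, anti to the C7–C6 ring bond with the side chain beside the carbonyl oxygen (Felkin–Anh), which puts the C8 hydroxyl cis to the C7 side chain.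

**Step 19**
Reactants: 23 C8 alcohol; 24 angelic acid
Product: 26 C8 angelate of 23, via angelic 2,4,6-trichlorobenzoic anhydride 25 (not isolated)
Conditions: 24, 2,4,6-trichlorobenzoyl chloride, Et3N, toluene, rt; then 23, 70 °C
Reagents that add atoms: angelic acid (24), C/C=C(/C)C(=O)O
Why: Yamaguchi-type esterification through the mixed 2,4,6-trichlorobenzoic anhydride without DMAP, the protocol that acylates hindered secondary alcohols with angelic acid without Z to E isomerisation to the tiglate.

**Step 20**
Reactants: 26 angelate dienone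
Product: 27 C3 alcohol of 26 (C3 hydroxyl on the same ring face as the C6, C7 and C8 substituents)
Conditions: NaBH4, CeCl3·7H2O, MeOH, −78 °C
Reagents that add atoms: none
Why: Luche 1,2-reduction of the cross-conjugated dienone: the cis alkenes hold the ring as a tub with the C6, C7 and C8 substituents on one face, so hydride should add to C3 from the open face and leave the hydroxyl on the substituted face, with the ester and silyl ethers untouched.

**Step 21**
Reactants: 27 bis-allylic alcohol
Product: 28 C1–C2 epoxide of 27 (epoxide oxygen cis to the C3 hydroxyl)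
Conditions: VO(acac)2 (5 mol %), t-BuOOH, CH2Cl2, 0 °C
Reagents that add atoms: tert-butyl hydroperoxide, CC(C)(C)OO
Why: Sharpless vanadium-directed epoxidation: the C3 hydroxyl delivers the peroxide oxygen to its own face, giving the cis epoxy alcohol as with medium-ring allylic alcohols, and C1=C2 should be preferred over C4=C5 because the latter is shielded and inductively deactivated by the allylic C6 silyloxy group; the electron-poor angelate and the undirected C11=C13 alkene are not touched.

**Step 22**
Reactants: 28 epoxy alcohol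
Product: 29 triol (free C3, C6 and C12 hydroxyls; C8 angelate; C1–C2 epoxide)
Conditions: HF·pyridine, pyridine, THF, 0 °C → rt
Reagents that add atoms: none
Why: Fluoride-mediated desilylation: buffered HF·pyridine cleaves the primary and the secondary allylic silyl ethers without base, so the angelate should neither migrate nor isomerise and the epoxy alcohol should not open or undergo Payne rearrangement.

**Step 23**
Reactants: 29 triol
Product: 30 CNP0500828.1
Conditions: TEMPO (cat.), PhI(OAc)2, CH2Cl2, rt
Reagents that add atoms: none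
Why: TEMPO/PhI(OAc)2 oxidative lactonisation: the primary allylic alcohol is oxidised first to the enal, the cis C6 hydroxyl closes the five-membered lactol and this is oxidised on to the α-methylene-γ-lactone, while the hindered secondary C3 alcohol reacts much more slowly; no stereocentre is formed.

**Compound list**

1 | (R)-(−)-carvone | CC1=CC[C@H](CC1=O)C(C)=C | starting material
2 | (5R)-5-(3-chloroprop-1-en-2-yl)-2-methylcyclohex-2-en-1-one | CC1=CC[C@H](CC1=O)C(=C)CCl | intermediate
3 | 2-[(1R)-4-methyl-5-oxocyclohex-3-en-1-yl]prop-2-en-1-yl acetate | CC1=CC[C@H](CC1=O)C(=C)COC(C)=O | intermediate (not isolated)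
4 | (5R)-5-(3-hydroxyprop-1-en-2-yl)-2-methylcyclohex-2-en-1-one | CC1=CC[C@H](CC1=O)C(=C)CO | intermediate
5 | (5R)-5-[3-(tert-butyldimethylsilyloxy)prop-1-en-2-yl]-2-methylcyclohex-2-en-1-one | CC1=CC[C@H](CC1=O)C(=C)CO[Si](C)(C)C(C)(C)C | intermediate
6 | (1R,4R,6R)-4-[3-(tert-butyldimethylsilyloxy)prop-1-en-2-yl]-1-methyl-7-oxabicyclo[4.1.0]heptan-2-one | C[C@@]12O[C@@H]1C[C@H](CC2=O)C(=C)CO[Si](C)(C)C(C)(C)C | intermediate
7 | 3-hydroxy derivative of 6, hydroxyl (C6) trans to the C7 side chain | C[C@@]12O[C@@H]1C[C@H]([C@H](O)C2=O)C(=C)CO[Si](C)(C)C(C)(C)C | intermediate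
8 | C6 4-nitrobenzoate, ester oxygen cis to the C7 side chain | C[C@@]12O[C@@H]1C[C@H]([C@@H](OC(=O)c3ccc(cc3)[N+](=O)[O-])C2=O)C(=C)CO[Si](C)(C)C(C)(C)C | intermediate
9 | C6 epimer of 7, hydroxyl cis to the C7 side chain | C[C@@]12O[C@@H]1C[C@H]([C@@H](O)C2=O)C(=C)CO[Si](C)(C)C(C)(C)C | intermediate
10 | C6 tert-butyldimethylsilyl ether of 9 | C[C@@]12O[C@@H]1C[C@H]([C@@H](O[Si](C)(C)C(C)(C)C)C2=O)C(=C)CO[Si](C)(C)C(C)(C)C | intermediate
11 | 4-(tert-butyldimethylsilyloxy)-5-[3-(tert-butyldimethylsilyloxy)prop-1-en-2-yl]-2-methylcyclohex-2-en-1-ol (4,5-cis; 1-hydroxyl trans) | CC1=C[C@H](O[Si](C)(C)C(C)(C)C)[C@@H](C[C@H]1O)C(=C)CO[Si](C)(C)C(C)(C)C | intermediate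
12 | 4-(tert-butyldimethylsilyloxy)-5-[3-(tert-butyldimethylsilyloxy)prop-1-en-2-yl]-2-methylcyclohex-2-en-1-one (4,5-cis) | CC1=C[C@H](O[Si](C)(C)C(C)(C)C)[C@@H](CC1=O)C(=C)CO[Si](C)(C)C(C)(C)C | intermediate
13 | 6-hydroxy derivative of 12, hydroxyl (C8) trans to the C7 side chain | CC1=C[C@H](O[Si](C)(C)C(C)(C)C)[C@@H]([C@@H](O)C1=O)C(=C)CO[Si](C)(C)C(C)(C)C | intermediate
14 | vinylmagnesium bromide | C=C[Mg]Br | starting material
15 | 4-(tert-butyldimethylsilyloxy)-5-[3-(tert-butyldimethylsilyloxy)prop-1-en-2-yl]-2-methyl-1-vinylcyclohex-2-ene-1,6-diol (C3 hydroxyl cis to C6/C7 substituents; C8 hydroxyl trans) | CC1=C[C@H](O[Si](C)(C)C(C)(C)C)[C@@H]([C@@H](O)[C@@]1(O)C=C)C(=C)CO[Si](C)(C)C(C)(C)C | intermediate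
16 | 3-(tert-butyldimethylsilyloxy)-2-[3-(tert-butyldimethylsilyloxy)prop-1-en-2-yl]-6-hydroxy-5-methyl-6-vinylcyclohex-4-en-1-one | CC1=C[C@H](O[Si](C)(C)C(C)(C)C)[C@@H](C(=O)[C@@]1(O)C=C)C(=C)CO[Si](C)(C)C(C)(C)C | intermediate
17 | 4-bromo-2-methylbut-1-ene | C=C(C)CCBr | starting material
18 | (3-methylbut-3-en-1-yl)magnesium bromide | C=C(C)CC[Mg]Br | intermediate
19 | (3-methylbut-3-en-1-yl)cerium dichloride | C=C(C)CC[Ce](Cl)Cl | intermediate (not isolated)
20 | 4-(tert-butyldimethylsilyloxy)-5-[3-(tert-butyldimethylsilyloxy)prop-1-en-2-yl]-2-methyl-6-(3-methylbut-3-en-1-yl)-1-vinylcyclohex-2-ene-1,6-diol (cis-diol) | CC1=C[C@H](O[Si](C)(C)C(C)(C)C)[C@@H]([C@@](O)(CCC(C)=C)[C@@]1(O)C=C)C(=C)CO[Si](C)(C)C(C)(C)C | intermediate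
21 | 3-(tert-butyldimethylsilyloxy)-4-[3-(tert-butyldimethylsilyloxy)prop-1-en-2-yl]-1,7-dimethyl-3,4,5,6-tetrahydronaphthalene-4a,8a-diol (cis fused) | O[C@]12C(C)=C[C@H](O[Si](C)(C)C(C)(C)C)[C@H](C(=C)CO[Si](C)(C)C(C)(C)C)[C@@]1(O)CCC(C)=C2 | intermediate
22 | (2Z,9Z)-4-(tert-butyldimethylsilyloxy)-5-[3-(tert-butyldimethylsilyloxy)prop-1-en-2-yl]-2,9-dimethylcyclodeca-2,9-diene-1,6-dione | O=C1CC/C(C)=C\C(=O)/C(C)=C\[C@H](O[Si](C)(C)C(C)(C)C)[C@@H]1C(=C)CO[Si](C)(C)C(C)(C)C | intermediate
23 | C8 alcohol of 22 (6-hydroxy-cyclodeca-2,9-dien-1-one) | O[C@@H]1CC/C(C)=C\C(=O)/C(C)=C\[C@H](O[Si](C)(C)C(C)(C)C)[C@@H]1C(=C)CO[Si](C)(C)C(C)(C)C | intermediate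
24 | angelic acid, (Z)-2-methylbut-2-enoic acid | C/C=C(/C)C(=O)O | starting material
25 | angelic 2,4,6-trichlorobenzoic anhydride | C/C=C(/C)C(=O)OC(=O)c1c(Cl)cc(Cl)cc1Cl | intermediate (not isolated)
26 | C8 angelate of 23 | C/C=C(/C)C(=O)O[C@@H]1CC/C(C)=C\C(=O)/C(C)=C\[C@H](O[Si](C)(C)C(C)(C)C)[C@@H]1C(=C)CO[Si](C)(C)C(C)(C)C | intermediate
27 | C3 alcohol of 26 (bis-allylic alcohol) | C/C=C(/C)C(=O)O[C@@H]1CC/C(C)=C\[C@H](O)/C(C)=C\[C@H](O[Si](C)(C)C(C)(C)C)[C@@H]1C(=C)CO[Si](C)(C)C(C)(C)C | intermediate
28 | C1–C2 epoxide of 27 (epoxide cis to the C3 hydroxyl) | C/C=C(/C)C(=O)O[C@@H]1CC[C@]2(C)O[C@@H]2[C@H](O)/C(C)=C\[C@H](O[Si](C)(C)C(C)(C)C)[C@@H]1C(=C)CO[Si](C)(C)C(C)(C)C | intermediate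
29 | triol from 28 (C3, C6, C12 hydroxyls free) | C/C=C(/C)C(=O)O[C@@H]1CC[C@]2(C)O[C@@H]2[C@H](O)/C(C)=C\[C@H](O)[C@@H]1C(=C)CO | intermediate
30 | CNP0500828.1 | C=C1C(=O)O[C@H]2/C=C(/C)[C@@H](O)[C@H]3O[C@@]3(C)CC[C@@H](OC(=O)/C(C)=C\C)[C@@H]12 | target

**Step count**

Total: 23 steps. Longest linear sequence: 22 steps (steps 1–13 and 15–23, from 1 to 30); step 14 is a one-step branch.

**Steps most likely to fail**

Step 20 (C3 reduction). Hydride may be delivered to both faces of the flexible ten-membered dienone, so that facial selectivity is poor, and 1,4-reduction may drain material. The fallback sets out from 21 and returns at 28; it installs the epoxide before the ring is opened and lets the epoxide, not the ring conformation, fix C3. On the rigid cis-fused bicycle the two ring-fusion hydroxyls direct VO(acac)2/t-BuOOH to their own face of the ring B alkene, giving the epoxy diol F1. Pb(OAc)4/K2CO3 then cleaves C3–C8 to the epoxy enedione F2. NaBH4 at −78 °C reduces the C8 ketone to the alcohol F3, and mixed-anhydride acylation with 24 (through 25) gives the angelate F4. Zn(BH4)2 in Et2O finally reduces the C3 carbonyl under chelation with the epoxide oxygen (1,2-induction to the anti epoxy alcohol), which gives 28.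

Step 18 (C8 reduction). Hydride may attack the C8 carbonyl from the face that leaves the hydroxyl trans to the C7 side chain, chemoselectivity against the dienone may erode, or the new alkoxide may close transannularly onto the dienone by oxa-Michael addition. The fallback sets out from 22 and returns at 26, and it uses the wrong facial preference instead of fighting it. Reduction gives the C8-epimeric alcohol F5, and a Mitsunobu esterification with 24 (PPh3, DIAD, toluene, 0 °C) inverts C8 while it installs the angelate, so no free alkoxide is carried forward.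

Step 21 (epoxidation). Oxygen may be transferred to C4=C5 instead of C1=C2 (loss of site selectivity), or the bis-allylic alcohol may be oxidised to the dienone. The fallback sets out from 27 and returns at 30; it changes the order of the last operations so that C4=C5 carries an allylic acyloxy group before the epoxidation. HF·pyridine gives the triol F6, TEMPO/PhI(OAc)2 closes the lactone to the hydroxy lactone F7, and VO(acac)2/t-BuOOH then epoxidises C1=C2, the only electron-rich alkene beside the free C3 hydroxyl, to give 30.

**Further compounds**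

F1 | step 20 | C1–C2 epoxide of 21 (epoxide cis to the ring-fusion hydroxyls) | O[C@]12C(C)=C[C@H](O[Si](C)(C)C(C)(C)C)[C@H](C(=C)CO[Si](C)(C)C(C)(C)C)[C@@]1(O)CC[C@]3(C)O[C@@H]32
F2 | step 20 | C1–C2 epoxy (Z)-enedione (epoxide analogue of 22) | O=C1CC[C@]2(C)O[C@@H]2C(=O)/C(C)=C\[C@H](O[Si](C)(C)C(C)(C)C)[C@@H]1C(=C)CO[Si](C)(C)C(C)(C)C
F3 | step 20 | C8 alcohol of F2 | O[C@@H]1CC[C@]2(C)O[C@@H]2C(=O)/C(C)=C\[C@H](O[Si](C)(C)C(C)(C)C)[C@@H]1C(=C)CO[Si](C)(C)C(C)(C)C
F4 | step 20 | C8 angelate of F3 | C/C=C(/C)C(=O)O[C@@H]1CC[C@]2(C)O[C@@H]2C(=O)/C(C)=C\[C@H](O[Si](C)(C)C(C)(C)C)[C@@H]1C(=C)CO[Si](C)(C)C(C)(C)C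
F5 | step 18 | C8 epimer of 23 | O[C@H]1CC/C(C)=C\C(=O)/C(C)=C\[C@H](O[Si](C)(C)C(C)(C)C)[C@@H]1C(=C)CO[Si](C)(C)C(C)(C)C
F6 | step 21 | desilylated triol of 27 | C/C=C(/C)C(=O)O[C@@H]1CC/C(C)=C\[C@H](O)/C(C)=C\[C@H](O)[C@@H]1C(=C)CO
F7 | step 21 | C3-hydroxy diene α-methylene lactone (1,2-deoxy analogue of 30) | C/C=C(/C)C(=O)O[C@@H]1CC/C(C)=C\[C@H](O)/C(C)=C\[C@@H]2OC(=O)C(=C)[C@H]12
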